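**Plan**

- Retrosynthesis: the 4'-O-benzyl ether is the only protecting group. Ring C is cut at O1–C2 and C2–C3 (Allan–Robinson), which leaves a symmetric ring A ω-methoxyacetophenone and a ring B aroic anhydride.
- Ring A is cut at C4a–C8a, and the open chain at C6–C7 and then C4a–C4, back to methoxyacetone, methyl methoxyacetate and dimethyl methoxymalonate.
- Enabling feature: ring A with C4 and C3 is one unbranched chain C8a–C8–C7–C6–C5–C4a–C4–C3. C8a, C7, C5 and C4 are carbonyl-level carbons, C8, C6 and C3 carry the methoxy groups, and C4a is the methylene between the C5 and C4 carbonyls, so the chain is a methoxylated 3,5,7-triketo ester.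
- Forward: chain assembly (C4a–C4, then C6–C7), Claisen closure of ring A (C4a–C8a), separate preparation of the ring B anhydride from 2,5-dimethoxyphenol, closure of ring C, hydrogenolysis.
- Stereochemistry: the target has no stereocentre, and the two labile centres of the open chain disappear on aromatisation.

Key step: step 3

Remark: the triketo ester is an interconverting mixture of keto–enol tautomers and diastereomers, drawn all-keto and used as such; its carbons are numbered as an octanoate, C1 (ester) to C8 corresponding to flavone C8a, C8, C7, C6, C5, C4a, C4 and C3.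

**Route**

Step 1
Reactants: 1 methoxyacetone; 2 methyl methoxyacetate (1.5 equiv)
Product: 3 1,5-dimethoxypentane-2,4-dione
Conditions: NaH (2.2 equiv), THF, 0 °C to reflux, slow addition of 1; then cold 1 M HCl
Reagents that add atoms: none
Why: Crossed Claisen condensation in which the more acidic ketone supplies the enolate at its methyl group and the ester the acyl group, with deprotonation of the product to its sodium 1,3-diketonate pulling the equilibrium toward the linear symmetric dione while the branched isomer from attack at the methoxymethylene should revert by retro-Claisen cleavage.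

Step 2
Reactants: 3 1,5-dimethoxypentane-2,4-dione; 4 dimethyl methoxymalonate
Product: 7 methyl 2,4,8-trimethoxy-3,5,7-trioxooctanoate, via dione dilithium dianion 5 (not isolated), via malonate lithium enolate 6 (not isolated)
Conditions: 3, LiN(i-Pr)2 (2.1 equiv), THF, −78 to 0 °C; separately 4, LiN(i-Pr)2 (1.0 equiv), THF, −78 °C; combine, 0 to 25 °C; then cold 1 M HCl
Reagents that add atoms: none
Why: Claisen-type acylation of a β-diketone 1,3-dianion at its more basic terminal carbanion by an ester, the ester being used as its preformed enolate 6, which has no further acidic hydrogen to quench 5 and still offers an ester carbonyl, as in the known acylations of such dianions by salts of β-keto esters.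

Step 3
Reactants: 7 methyl 2,4,8-trimethoxy-3,5,7-trioxooctanoate
Product: 9 2-methoxy-1-(2,4,6-trihydroxy-3,5-dimethoxyphenyl)ethan-1-one, via cyclohexane-1,3,5-trione tautomer 8 (not isolated)
Conditions: Mg(OMe)2 (4 equiv), degassed MeOH, 25 °C then reflux, Ar; then cold 1 M HCl
Reagents that add atoms: none
Why: Mg(OMe)2 turns 7 into chelated enolates, and the carbanion at C6 (the methylene between the C5 and C7 ketones, the future C4a) adds to the C1 ester carbonyl (the future C8a); loss of methoxide from the tetrahedral adduct gives the cyclic trione 8, whose threefold enolisation to the arene 9 makes the sequence irreversible. The closest known reaction is the Mg(OMe)2- or methoxide-mediated intramolecular Claisen (Dieckmann-type) cyclisation of 3,5,7-triketo esters to acylphloroglucinols, applied here to a chain with methoxy groups at C2, C4 and C8. Ring A closes in the 6-exo-trig mode, the carbanion attacking an ester C=O that lies outside the forming six-membered ring. No stereocentre is created, and the two epimerisable methoxy-bearing centres of 7 become sp2 carbons of the arene. The step needs Claisen closure to win over aldol closure and O-acylation: an aldol from C2 onto the C7 ketone would leave a quaternary C(OMe)(CO2Me) carbon that cannot aromatise and should revert, an aldol from C8 onto C3 would need enolisation of the least acidic terminal methoxymethylene, and the 2-pyranone from O-attack is reopened by methoxide, so 9 is the only irreversible exit. Chelation of magnesium by the 1,3-dioxygen pairs should hold the chain folded and shield the ketones from methanolysis, and oxygen is excluded because the phenolate of 9 is easily oxidised.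

Step 4
Reactants: 10 2,5-dimethoxyphenol
Product: 11 1-(benzyloxy)-2,5-dimethoxybenzene
Conditions: BnBr (1.1 equiv), K2CO3 (2 equiv), DMF, 60 °C
Reagents that add atoms: benzyl bromide, BrCc1ccccc1
Why: Williamson ether synthesis, the potassium phenoxide displacing bromide from the benzylic halide in an SN2 reaction.

Step 5
Reactants: 11 1-(benzyloxy)-2,5-dimethoxybenzene
Product: 12 1-(benzyloxy)-4-bromo-2,5-dimethoxybenzene
Conditions: N-bromosuccinimide (1.02 equiv), MeCN, 0 to 25 °C, dark
Reagents that add atoms: N-bromosuccinimide, O=C1CCC(=O)N1Br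
Why: Electrophilic aromatic bromination at C4, which is para to the benzyloxy group and ortho to the 5-methoxy group and is the only doubly activated position not flanked by two substituents, as in the 5-bromination of 1,2,4-trimethoxybenzene.

Step 6
Reactants: 12 1-(benzyloxy)-4-bromo-2,5-dimethoxybenzene
Product: 14 4-(benzyloxy)-2,5-dimethoxybenzoic acid, via aryllithium 13 (not isolated)
Conditions: n-BuLi (1.05 equiv), THF, −78 °C; CO2 (gas), −78 to 25 °C; then 1 M HCl
Reagents that add atoms: carbon dioxide, O=C=O
Why: Bromine–lithium exchange is faster at −78 °C than benzylic or ortho deprotonation, and carboxylation of the aryllithium 13 with CO2 gives the lithium benzoate, which acid releases as 14.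

Step 7
Reactants: 14 4-(benzyloxy)-2,5-dimethoxybenzoic acid (2 equiv)
Product: 15 4-(benzyloxy)-2,5-dimethoxybenzoic anhydride
Conditions: N,N'-dicyclohexylcarbodiimide (0.5 equiv), CH2Cl2, 0 to 25 °C; filtration
Reagents that add atoms: none
Why: Carbodiimide-mediated dehydration, in which the O-acylisourea from one molecule of acid is attacked by the carboxylate of a second to give the symmetric anhydride and the insoluble urea.

Step 8
Reactants: 9 2-methoxy-1-(2,4,6-trihydroxy-3,5-dimethoxyphenyl)ethan-1-one; 15 4-(benzyloxy)-2,5-dimethoxybenzoic anhydride (4 equiv)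
Product: 17 2-[4-(benzyloxy)-2,5-dimethoxyphenyl]-5,7-dihydroxy-3,6,8-trimethoxy-4H-chromen-4-one, via 5,7-di-O-aroyl flavone 16 (not isolated)
Conditions: Et3N, 160 °C (bath), N2; then KOH, MeOH–H2O, reflux, 30 min; then 1 M HCl
Reagents that add atoms: none
Why: Allan–Robinson condensation in which the phenols are O-aroylated, the methoxyacetyl methylene is C-aroylated and the resulting 1,3-diketone cyclodehydrates onto an ortho oxygen to form C2–C3 and O1–C2 of ring C, the symmetry of 9 making both ortho hydroxyls equivalent and the brief alkaline hydrolysis cleaving only the two aryl esters of 16.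

Step 9
Reactants: 17 2-[4-(benzyloxy)-2,5-dimethoxyphenyl]-5,7-dihydroxy-3,6,8-trimethoxy-4H-chromen-4-one
Product: 18 5,7,4'-trihydroxy-3,6,8,2',5'-pentamethoxyflavone
Conditions: H2 (1 atm), 10% Pd/C, EtOAc–MeOH, 25 °C
Reagents that add atoms: none
Why: Catalytic hydrogenolysis of the benzyl aryl ether over palladium on carbon, under which the tetrasubstituted C2=C3 bond of the pyranone and the aryl methyl ethers should remain untouched.

**Compound list**

1 | methoxyacetone (1-methoxypropan-2-one) | COCC(C)=O | starting material
2 | methyl methoxyacetate | COCC(=O)OC | starting material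
3 | 1,5-dimethoxypentane-2,4-dione | COCC(=O)CC(=O)COC | intermediate
4 | dimethyl methoxymalonate | COC(C(=O)OC)C(=O)OC | starting material
5 | dilithium 1,5-dimethoxypenta-1,3-diene-2,4-diolate (1,3-dianion of 3) | [Li+].[Li+].COC=C([O-])C=C([O-])COC | intermediate
6 | lithium enolate of dimethyl methoxymalonate | [Li+].COC(C(=O)OC)=C([O-])OC | intermediate
7 | methyl 2,4,8-trimethoxy-3,5,7-trioxooctanoate (tautomers and diastereomers) | COCC(=O)CC(=O)C(OC)C(=O)C(OC)C(=O)OC | intermediate
8 | 2-(methoxyacetyl)-4,6-dimethoxycyclohexane-1,3,5-trione | COCC(=O)C1C(=O)C(OC)C(=O)C(OC)C1=O | intermediate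
9 | 2-methoxy-1-(2,4,6-trihydroxy-3,5-dimethoxyphenyl)ethan-1-one | COCC(=O)c1c(O)c(OC)c(O)c(OC)c1O | intermediate
10 | 2,5-dimethoxyphenol | COc1ccc(OC)c(O)c1 | starting material
11 | 1-(benzyloxy)-2,5-dimethoxybenzene | COc1ccc(OC)c(OCc2ccccc2)c1 | intermediate
12 | 1-(benzyloxy)-4-bromo-2,5-dimethoxybenzene | COc1cc(OCc2ccccc2)c(OC)cc1Br | intermediate
13 | [4-(benzyloxy)-2,5-dimethoxyphenyl]lithium | [Li]c1cc(OC)c(OCc2ccccc2)cc1OC | intermediate
14 | 4-(benzyloxy)-2,5-dimethoxybenzoic acid | COc1cc(OCc2ccccc2)c(OC)cc1C(=O)O | intermediate
15 | 4-(benzyloxy)-2,5-dimethoxybenzoic anhydride | COc1cc(OCc2ccccc2)c(OC)cc1C(=O)OC(=O)c1cc(OC)c(OCc2ccccc2)cc1OC | intermediate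
16 | 2-[4-(benzyloxy)-2,5-dimethoxyphenyl]-3,6,8-trimethoxy-4-oxo-4H-chromene-5,7-diyl bis[4-(benzyloxy)-2,5-dimethoxybenzoate] | COc1cc(-c2oc3c(OC)c(OC(=O)c4cc(OC)c(OCc5ccccc5)cc4OC)c(OC)c(OC(=O)c4cc(OC)c(OCc5ccccc5)cc4OC)c3c(=O)c2OC)c(OC)cc1OCc1ccccc1 | intermediate
17 | 2-[4-(benzyloxy)-2,5-dimethoxyphenyl]-5,7-dihydroxy-3,6,8-trimethoxy-4H-chromen-4-one | COc1cc(-c2oc3c(OC)c(O)c(OC)c(O)c3c(=O)c2OC)c(OC)cc1OCc1ccccc1 | intermediate
18 | 5,7,4'-trihydroxy-3,6,8,2',5'-pentamethoxyflavone | COc1cc(-c2oc3c(OC)c(O)c(OC)c(O)c3c(=O)c2OC)c(OC)cc1O | target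

**Step count and risks**

Total steps: 9. Longest linear sequence: 6 steps (steps 4 to 9, from 10); the ring A branch (steps 1 to 3) joins at step 8.

Steps most likely to fail:

1. Step 3. Methanolysis of the chain at the C3 ketone (retro-Claisen cleavage), deactivation of the ester by enolisation at C2, or air oxidation of the phenolate could outpace ring closure. The fallback sets out from 7 and comes back at 9. The chain is first taken out of its base-labile open form by lactonisation (DBU, toluene, 80 °C, then dilute HCl) to 4-hydroxy-3,5-dimethoxy-6-(3-methoxy-2-oxopropyl)-2H-pyran-2-one F4, which can be purified by crystallisation. F4 is then treated with Mg(OMe)2 in degassed MeOH under the ring-opening and Claisen recyclisation known for 6-(2-oxoalkyl)-4-hydroxy-2-pyranones, which should deliver 9 from a defined, storable precursor.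

2. Step 2. The charge-delocalised malonate enolate may acylate too slowly, so that the dianion is lost by proton abstraction or self-condensation before the C–C bond forms. The fallback sets out from 2 and comes back at 7, and builds the chain through the C4–C5 bond instead. Claisen self-condensation of 2 (NaH, THF) should give methyl 2,4-dimethoxy-3-oxobutanoate F1. NaH and then n-BuLi (THF, 0 °C) convert it into the sodium lithium 1,3-dianion of methyl 2,4-dimethoxy-3-oxobutanoate F2. F2 is acylated at its terminal carbon by the sodium enolate of methyl 4-methoxy-3-oxobutanoate F3, made from the commercial keto ester COCC(=O)CC(=O)OC and NaH. This is the precedented pairing of a β-keto ester dianion with a β-keto ester salt, and acidic quench gives 7.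

3. Step 8. C-aroylation by the hindered ortho-methoxy aroyl group may stall at the tri-O-aroyl stage, or the electron-rich ketone may degrade at 160 °C. The fallback sets out from 14, uses 9, and comes back at 16 by a stepwise Baker–Venkataraman sequence at low temperature. Oxalyl chloride with catalytic DMF in CH2Cl2 converts 14 into 4-(benzyloxy)-2,5-dimethoxybenzoyl chloride F5. F5 (3.3 equiv) in pyridine acylates 9 to 2-(methoxyacetyl)-4,6-dimethoxybenzene-1,3,5-triyl tris[4-(benzyloxy)-2,5-dimethoxybenzoate] F6. Powdered KOH in pyridine at 50 °C induces O-to-C aroyl migration to 1-[2-hydroxy-3,5-dimethoxy-4,6-bis(aroyloxy)phenyl]-3-[4-(benzyloxy)-2,5-dimethoxyphenyl]-2-methoxypropane-1,3-dione F7 (aroyl = 4-(benzyloxy)-2,5-dimethoxybenzoyl). Cyclodehydration of F7 in AcOH with NaOAc at reflux gives 16, which is hydrolysed to 17 as in the second stage of step 8.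

**Further compounds**

F1 | step 2 | methyl 2,4-dimethoxy-3-oxobutanoate | COCC(=O)C(OC)C(=O)OC
F2 | step 2 | sodium lithium 1,3-dianion of methyl 2,4-dimethoxy-3-oxobutanoate | [Na+].[Li+].COC=C([O-])C(OC)=C([O-])OC
F3 | step 2 | sodium enolate of methyl 4-methoxy-3-oxobutanoate | [Na+].COCC([O-])=CC(=O)OC
F4 | step 3 | 4-hydroxy-3,5-dimethoxy-6-(3-methoxy-2-oxopropyl)-2H-pyran-2-one | COCC(=O)CC1=C(OC)C(O)=C(OC)C(=O)O1
F5 | step 8 | 4-(benzyloxy)-2,5-dimethoxybenzoyl chloride | COc1cc(OCc2ccccc2)c(OC)cc1C(Cl)=O
F6 | step 8 | 2-(methoxyacetyl)-4,6-dimethoxybenzene-1,3,5-triyl tris[4-(benzyloxy)-2,5-dimethoxybenzoate] | COCC(=O)c1c(OC(=O)c2cc(OC)c(OCc3ccccc3)cc2OC)c(OC)c(OC(=O)c2cc(OC)c(OCc3ccccc3)cc2OC)c(OC)c1OC(=O)c1cc(OC)c(OCc2ccccc2)cc1OC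
F7 | step 8 | 1-[2-hydroxy-3,5-dimethoxy-4,6-bis(aroyloxy)phenyl]-3-[4-(benzyloxy)-2,5-dimethoxyphenyl]-2-methoxypropane-1,3-dione (aroyl = 4-(benzyloxy)-2,5-dimethoxybenzoyl) | COC(C(=O)c1cc(OC)c(OCc2ccccc2)cc1OC)C(=O)c1c(O)c(OC)c(OC(=O)c2cc(OC)c(OCc3ccccc3)cc2OC)c(OC)c1OC(=O)c1cc(OC)c(OCc2ccccc2)cc1OC
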